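**Retrosynthetic overview**
1. The target comes from bis-silyl ether 23 by desilylation. Ester 23 comes from the 8-epi alcohol 21 by Mitsunobu esterification, which acylates and inverts C8 in one operation.
2. Key disconnection C7–C8, closing the ten-membered ring (second ring, formed last). The β-carbon of a preformed butenolide is normally an acceptor. As the γ-terminus of an allylchromium it becomes a lactone homoenolate equivalent and attacks the C8 aldehyde, regenerating the exo-methylene group.
3. The butenolide (first ring) comes from ring-closing metathesis of the 2-(bromomethyl)acrylate of a C6 allylic alcohol, itself made by catalytic asymmetric alkenylzinc addition to the C6 aldehyde.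
4. C1=C10 comes from an E-selective Wittig reaction with a stabilised ylide that carries C14 as an ester and C8 as a dioxolane.
5. C4 and the two differentiated arms (C1–C3 and C5–C6) come from asymmetric Baeyer–Villiger desymmetrisation of tert-butyl 4-oxocyclohexanecarboxylate.

Assumption: labels C1–C15 follow germacrane numbering of the target (ring C1–C10; C11–C13 lactone side chain with C12 the carbonyl; C14 on C10; C15 on C4). Compounds 1, 4, 5, 10, 16 and 22 are taken as catalogue chemicals.

**Route**

Step 1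
Reactants: 1 tert-butyl 4-oxocyclohexane-1-carboxylate
Product: 2 tert-butyl (4S)-7-oxooxepane-4-carboxylate
Conditions: Sc(OTf)3 (5 mol%), C2-symmetric amino-acid-derived N,N'-dioxide ligand (5 mol%, enantiomer giving the S lactone), m-CPBA (1.2 equiv), EtOAc, −20 °C
Reagents that add atoms: m-CPBA, O=C(OO)c1cccc(Cl)c1
Why: Catalytic asymmetric Baeyer–Villiger desymmetrisation, in which the equatorial ester locks the chair and the chiral Sc(OTf)3 complex lets only one of the two enantiotopic CH2 groups migrate in the Criegee adduct, setting C4 as S and at the same time differentiating the arms (C1 acyl, C6 alkoxy).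

Step 2
Reactants: 2 tert-butyl (4S)-7-oxooxepane-4-carboxylate
Product: 3 tert-butyl (2S)-2-(2-hydroxyethyl)-5-oxopentanoate
Conditions: i-Bu2AlH (1.05 equiv), CH2Cl2, −78 °C; aq. work-up; used crude
Reagents that add atoms: none
Why: Partial lactone reduction, in which the unhindered seven-membered lactone takes up hydride much faster than the α-branched tert-butyl ester and the tetrahedral aluminate survives at −78 °C, so hydrolysis gives the open ε-hydroxy aldehyde with C4 untouched.

Step 3
Reactants: 4 [2-(1,3-dioxolan-2-yl)ethyl]triphenylphosphonium bromide; 5 methyl chloroformate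
Product: 7 methyl 3-(1,3-dioxolan-2-yl)-2-(triphenylphosphoranylidene)propanoate, via dioxolanylethylidene ylide 6 (not isolated)
Conditions: NaN(SiMe3)2 (2.05 equiv), THF, −78 → 0 °C; ClCO2Me (1.0 equiv), −78 °C → rt
Reagents that add atoms: none
Why: C-acylation of a non-stabilised ylide (Bestmann-type ylide acylation), after which the second equivalent of base deprotonates the acylphosphonium salt to give the shelf-stable ester ylide that carries C8–C10 and C14.

Step 4
Reactants: 3 tert-butyl (2S)-2-(2-hydroxyethyl)-5-oxopentanoate; 7 methyl 3-(1,3-dioxolan-2-yl)-2-(triphenylphosphoranylidene)propanoate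
Product: 8 7-tert-butyl 1-methyl (2E,6S)-2-[(1,3-dioxolan-2-yl)methyl]-6-(2-hydroxyethyl)hept-2-enedioate
Conditions: toluene, 80 °C, 16 h
Reagents that add atoms: none
Why: Wittig olefination with an α-substituted stabilised ylide is E-selective (ester trans to the C2 chain), which places C9 cis to C2 exactly as in the target ring alkene, and it tolerates the free primary alcohol.

Step 5
Reactants: 8 7-tert-butyl 1-methyl (2E,6S)-2-[(1,3-dioxolan-2-yl)methyl]-6-(2-hydroxyethyl)hept-2-enedioate
Product: 9 7-tert-butyl 1-methyl (2E,6S)-2-[(1,3-dioxolan-2-yl)methyl]-6-(2-oxoethyl)hept-2-enedioate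
Conditions: Dess–Martin periodinane (1.2 equiv), CH2Cl2, 0 °C → rt
Reagents that add atoms: none
Why: Dess–Martin oxidation is neutral and fast, stops at the C6 aldehyde, and leaves the acetal, both esters, the enoate and the C4 centre (not α to the new carbonyl) untouched.

Step 6
Reactants: 9 7-tert-butyl 1-methyl (2E,6S)-2-[(1,3-dioxolan-2-yl)methyl]-6-(2-oxoethyl)hept-2-enedioate; 10 hex-1-yne
Product: 13 7-tert-butyl 1-methyl (2E,6S)-2-[(1,3-dioxolan-2-yl)methyl]-6-[(2R,3E)-2-hydroxyoct-3-en-1-yl]hept-2-enedioate, via hexenyl(dicyclohexyl)borane 11 (not isolated), via hexenyl(methyl)zinc 12 (not isolated)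
Conditions: 10, Cy2BH, hexane, 0 °C → rt; Me2Zn, −78 °C; (−)-MIB (5 mol%), then 9, −30 → 0 °C; aq. work-up
Reagents that add atoms: none
Why: Oppolzer-type catalytic asymmetric alkenylzinc addition (hydroboration, boron-to-zinc exchange, amino-alcohol-accelerated 1,2-addition), in which the MIB–zinc complex delivers the alkenyl group to the Si face of the aldehyde and sets C6 as R under catalyst control, esters and acetal are inert to organozincs, and material from the minor enantiomer of 2 becomes a separable diastereomer.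

Step 7
Reactants: 13 7-tert-butyl 1-methyl (2E,6S)-2-[(1,3-dioxolan-2-yl)methyl]-6-[(2R,3E)-2-hydroxyoct-3-en-1-yl]hept-2-enedioate
Product: 14 (2E,6S,8R,9E)-2-[(1,3-dioxolan-2-yl)methyl]-6-(hydroxymethyl)tetradeca-2,9-diene-1,8-diol
Conditions: LiAlH4 (4 equiv), Et2O, 0 °C; aq. NaOH work-up
Reagents that add atoms: none
Why: Exhaustive hydride reduction converts the enoate (1,2-reduction, geometry kept) and the tert-butyl ester into the C14 and C15 primary alcohols in one operation, while the dioxolane and both alkenes are inert to LiAlH4 at 0 °C and no stereocentre is affected.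

Step 8
Reactants: 14 (2E,6S,8R,9E)-2-[(1,3-dioxolan-2-yl)methyl]-6-(hydroxymethyl)tetradeca-2,9-diene-1,8-diol
Product: 15 (2E,6S,8R,9E)-1-(tert-butyldiphenylsilyloxy)-6-[(tert-butyldiphenylsilyloxy)methyl]-2-[(1,3-dioxolan-2-yl)methyl]tetradeca-2,9-dien-8-ol
Conditions: TBDPSCl (2.1 equiv), imidazole (4 equiv), CH2Cl2, 0 °C
Reagents that add atoms: tert-butyl(chloro)diphenylsilane (TBDPSCl), CC(C)(C)[Si](Cl)(c1ccccc1)c1ccccc1
Why: Sterically controlled silylation, in which the bulky chlorosilane caps both primary alcohols and leaves the secondary allylic C6 alcohol free, and the acid-stable TBDPS group is chosen to survive the later acetal hydrolysis.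

Step 9
Reactants: 15 (2E,6S,8R,9E)-1-(tert-butyldiphenylsilyloxy)-6-[(tert-butyldiphenylsilyloxy)methyl]-2-[(1,3-dioxolan-2-yl)methyl]tetradeca-2,9-dien-8-ol; 16 2-(bromomethyl)prop-2-enoic acid
Product: 17 2-(bromomethyl)acrylate ester of 15 at the C6 oxygen (4S,6R)
Conditions: DCC (1.3 equiv), DMAP (5 mol%), CH2Cl2, 0 °C
Reagents that add atoms: none
Why: Steglich esterification occurs at oxygen with retention at C6, and the low DMAP loading and low temperature keep the allylic bromide intact.

Step 10
Reactants: 17 2-(bromomethyl)acrylate ester of 15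
Product: 18 (5R)-3-(bromomethyl)-5-[(2S,5E)-7-(tert-butyldiphenylsilyloxy)-2-[(tert-butyldiphenylsilyloxy)methyl]-6-[(1,3-dioxolan-2-yl)methyl]hept-5-en-1-yl]furan-2(5H)-one
Conditions: second-generation Grubbs catalyst (5 mol%), toluene (5 mM), 80 °C
Reagents that add atoms: none
Why: Ring-closing metathesis closes the five-membered butenolide (first ring) between C7 and C11 with loss of hex-1-ene, the hindered trisubstituted C1=C10 alkene stays out of the reaction, and C6 is not touched.

Step 11
Reactants: 18 (5R)-3-(bromomethyl)butenolide acetal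
Product: 19 (5R)-3-(bromomethyl)-5-[(2S,5E)-7-(tert-butyldiphenylsilyloxy)-2-[(tert-butyldiphenylsilyloxy)methyl]-6-(2-oxoethyl)hept-5-en-1-yl]furan-2(5H)-one
Conditions: p-TsOH·H2O (10 mol%), acetone/H2O (10:1), rt; used at once
Reagents that add atoms: water, O
Why: Mild acid-catalysed acetal hydrolysis frees the C8 aldehyde while the TBDPS ethers, the allylic bromide and the butenolide survive, and the β,γ-unsaturated aldehyde is used immediately to avoid drift into conjugation.

Step 12
Reactants: 19 (5R)-3-(bromomethyl)butenolide aldehyde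
Product: 21 (1(10)E,4S,6R,7R,8S)-14,15-bis(tert-butyldiphenylsilyloxy)-8-hydroxygermacra-1(10),11(13)-dien-6,12-olide, via allylchromium dichloride 20 (not isolated)
Conditions: CrCl2 (8 equiv), THF, rt, 19 added by syringe pump over 12 h (final 1 mM); aq. work-up
Reagents that add atoms: none
Why: Intramolecular Nozaki–Hiyama–Kishi (Barbier-type) allylation, in which two equivalents of CrCl2 turn the bromomethylbutenolide into the trivalent-chromium allyl species 20, so that C7 (the β-carbon of the unsaturated lactone, normally an acceptor) attacks the equally electrophilic aldehyde carbon C8 as a lactone homoenolate equivalent with allylic transposition that restores the exo-methylene; C8 adds to the butenolide face anti to the C5 chain (trans-6,7 lactone, C7 set), and the ring-locked E-allyl geometry in a closed chair transition state with C9 equatorial gives the 7,8-anti carbinol (8S).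

Step 13
Reactants: 21 (1(10)E,4S,6R,7R,8S)-14,15-bis(tert-butyldiphenylsilyloxy)-8-hydroxygermacra-1(10),11(13)-dien-6,12-olide; 22 methacrylic acid
Product: 23 (1(10)E,4S,6R,7S,8R)-14,15-bis(tert-butyldiphenylsilyloxy)-8-(methacryloyloxy)germacra-1(10),11(13)-dien-6,12-olide
Conditions: PPh3 (2 equiv), DIAD (2 equiv), 22 (2 equiv), toluene, 0 °C → rt
Reagents that add atoms: none
Why: Mitsunobu esterification, in which methacrylate displaces the alkoxyphosphonium salt of the 8S alcohol in an SN2 step, so acylation and inversion to the required 8R configuration happen in the same operation (the C7 descriptor changes only because CIP priorities change).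

Step 14
Reactants: 23 (1(10)E,4S,6R,7S,8R)-14,15-bis(tert-butyldiphenylsilyloxy)-8-(methacryloyloxy)germacra-1(10),11(13)-dien-6,12-olide
Product: 24 (1(10)E,4S,6R,7S,8R)-14,15-dihydroxy-8-(methacryloyloxy)germacra-1(10),11(13)-dien-6,12-olide (CNP0546547.2)
Conditions: HF·pyridine, THF/pyridine, 0 °C → rt
Reagents that add atoms: none
Why: Fluoride-mediated desilylation under buffered, non-basic conditions removes both TBDPS groups without conjugate addition to the α-methylene lactone, ester cleavage or acyl migration.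

**Compound list**
1 | tert-butyl 4-oxocyclohexane-1-carboxylate | O=C1CCC(CC1)C(=O)OC(C)(C)C | starting material
2 | tert-butyl (4S)-7-oxooxepane-4-carboxylate | O=C1CC[C@H](C(=O)OC(C)(C)C)CCO1 | intermediate
3 | tert-butyl (2S)-2-(2-hydroxyethyl)-5-oxopentanoate | O=CCC[C@H](C(=O)OC(C)(C)C)CCO | intermediate
4 | [2-(1,3-dioxolan-2-yl)ethyl]triphenylphosphonium bromide | [Br-].C1COC(CC[P+](c2ccccc2)(c2ccccc2)c2ccccc2)O1 | starting material
5 | methyl chloroformate | COC(=O)Cl | starting material
6 | [2-(1,3-dioxolan-2-yl)ethylidene]triphenylphosphorane | C1COC(CC=P(c2ccccc2)(c2ccccc2)c2ccccc2)O1 | intermediate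
7 | methyl 3-(1,3-dioxolan-2-yl)-2-(triphenylphosphoranylidene)propanoate | COC(=O)C(CC1OCCO1)=P(c1ccccc1)(c1ccccc1)c1ccccc1 | intermediate
8 | 7-tert-butyl 1-methyl (2E,6S)-2-[(1,3-dioxolan-2-yl)methyl]-6-(2-hydroxyethyl)hept-2-enedioate | O1CCOC1C/C(C(=O)OC)=C\CC[C@H](C(=O)OC(C)(C)C)CCO | intermediate
9 | 7-tert-butyl 1-methyl (2E,6S)-2-[(1,3-dioxolan-2-yl)methyl]-6-(2-oxoethyl)hept-2-enedioate | O1CCOC1C/C(C(=O)OC)=C\CC[C@H](C(=O)OC(C)(C)C)CC=O | intermediate
10 | hex-1-yne | C#CCCCC | starting material
11 | dicyclohexyl[(E)-hex-1-enyl]borane | CCCC/C=C/B(C1CCCCC1)C1CCCCC1 | intermediate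
12 | [(E)-hex-1-enyl](methyl)zinc | CCCC/C=C/[Zn]C | intermediate
13 | 7-tert-butyl 1-methyl (2E,6S)-2-[(1,3-dioxolan-2-yl)methyl]-6-[(2R,3E)-2-hydroxyoct-3-en-1-yl]hept-2-enedioate | O1CCOC1C/C(C(=O)OC)=C\CC[C@H](C(=O)OC(C)(C)C)C[C@@H](O)/C=C/CCCC | intermediate
14 | (2E,6S,8R,9E)-2-[(1,3-dioxolan-2-yl)methyl]-6-(hydroxymethyl)tetradeca-2,9-diene-1,8-diol | O1CCOC1C/C(CO)=C\CC[C@H](CO)C[C@@H](O)/C=C/CCCC | intermediate
15 | (2E,6S,8R,9E)-1-(tert-butyldiphenylsilyloxy)-6-[(tert-butyldiphenylsilyloxy)methyl]-2-[(1,3-dioxolan-2-yl)methyl]tetradeca-2,9-dien-8-ol | O1CCOC1C/C(CO[Si](c1ccccc1)(c1ccccc1)C(C)(C)C)=C\CC[C@H](CO[Si](c1ccccc1)(c1ccccc1)C(C)(C)C)C[C@@H](O)/C=C/CCCC | intermediate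
16 | 2-(bromomethyl)prop-2-enoic acid | C=C(CBr)C(=O)O | starting material
17 | 2-(bromomethyl)acrylate of 15 at the C6 oxygen (4S,6R; both alkenes E) | O1CCOC1C/C(CO[Si](c1ccccc1)(c1ccccc1)C(C)(C)C)=C\CC[C@H](CO[Si](c1ccccc1)(c1ccccc1)C(C)(C)C)C[C@@H](OC(=O)C(=C)CBr)/C=C/CCCC | intermediate
18 | (5R)-3-(bromomethyl)-5-[(2S,5E)-7-(tert-butyldiphenylsilyloxy)-2-[(tert-butyldiphenylsilyloxy)methyl]-6-[(1,3-dioxolan-2-yl)methyl]hept-5-en-1-yl]furan-2(5H)-one | O1CCOC1C/C(CO[Si](c1ccccc1)(c1ccccc1)C(C)(C)C)=C\CC[C@H](CO[Si](c1ccccc1)(c1ccccc1)C(C)(C)C)C[C@H]1OC(=O)C(CBr)=C1 | intermediate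
19 | (5R)-3-(bromomethyl)-5-[(2S,5E)-7-(tert-butyldiphenylsilyloxy)-2-[(tert-butyldiphenylsilyloxy)methyl]-6-(2-oxoethyl)hept-5-en-1-yl]furan-2(5H)-one | O=CC/C(CO[Si](c1ccccc1)(c1ccccc1)C(C)(C)C)=C\CC[C@H](CO[Si](c1ccccc1)(c1ccccc1)C(C)(C)C)C[C@H]1OC(=O)C(CBr)=C1 | intermediate
20 | allylchromium dichloride derived from 19 (CrCl2 in place of Br on C13) | O=CC/C(CO[Si](c1ccccc1)(c1ccccc1)C(C)(C)C)=C\CC[C@H](CO[Si](c1ccccc1)(c1ccccc1)C(C)(C)C)C[C@H]1OC(=O)C(C[Cr](Cl)Cl)=C1 | intermediate
21 | (1(10)E,4S,6R,7R,8S)-14,15-bis(tert-butyldiphenylsilyloxy)-8-hydroxygermacra-1(10),11(13)-dien-6,12-olide (8α-OH, trans-6,7 lactone) | O[C@H]1C/C(CO[Si](c3ccccc3)(c3ccccc3)C(C)(C)C)=C\CC[C@H](CO[Si](c3ccccc3)(c3ccccc3)C(C)(C)C)C[C@H]2OC(=O)C(=C)[C@H]12 | intermediate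
22 | methacrylic acid | C=C(C)C(=O)O | starting material
23 | (1(10)E,4S,6R,7S,8R)-14,15-bis(tert-butyldiphenylsilyloxy)-8-(methacryloyloxy)germacra-1(10),11(13)-dien-6,12-olide | C=C(C)C(=O)O[C@@H]1C/C(CO[Si](c3ccccc3)(c3ccccc3)C(C)(C)C)=C\CC[C@H](CO[Si](c3ccccc3)(c3ccccc3)C(C)(C)C)C[C@H]2OC(=O)C(=C)[C@H]12 | intermediate
24 | (1(10)E,4S,6R,7S,8R)-14,15-dihydroxy-8-(methacryloyloxy)germacra-1(10),11(13)-dien-6,12-olide | C=C(C)C(=O)O[C@@H]1C/C(CO)=C\CC[C@H](CO)C[C@H]2OC(=O)C(=C)[C@H]12 | target

**Step count**
Total: 14 steps. Longest linear sequence: 13 steps (steps 1, 2 and 4–14). Step 3 is the one-step side branch.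

**Three steps most likely to fail**

Step 12 (ring closure). A ten-membered closure through a ring carbon of the butenolide competes with protonation or dimerisation of the allylchromium, and the C8 configuration rests on a transition-state model. The fallback replaces the reductive Barbier closure by an isolable allylmetal and an open, Lewis-acid-promoted transition state. It sets out from 19 and comes back at 23.
- Treating 19 with (Bu3Sn)2 and catalytic Pd(PPh3)4 in THF gives the allylstannane aldehyde F1.
- Slow addition of F1 to BF3·OEt2 in CH2Cl2 at −78 °C under high dilution closes the same C7–C8 bond by SE2' attack through an antiperiplanar open transition state.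
- This open transition state favours the 7,8-syn adduct, the 8R alcohol F2.
- Acylation of F2 with methacrylic anhydride, Et3N and DMAP gives 23 directly with retention, so the Mitsunobu step is not needed. Any 8R material formed in step 12 itself can be used the same way.

Step 13 (Mitsunobu inversion). SN2 displacement at a medium-ring carbinol next to a branched carbon may lose to elimination. The fallback changes from displacement to an oxidation–reduction sequence. It sets out from 21 and comes back at 23.
- Dess–Martin oxidation of 21 under buffered conditions gives the C8 ketone F3.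
- F3 is kept cold and free of base because the C6 acyloxy group is β to the ketone.
- F3 is reduced at once with an oxazaborolidine/BH3·SMe2 system (CBS reduction), using the catalyst enantiomer chosen for hydride delivery to the α face. NaBH4/CeCl3 at −78 °C is used instead if substrate control is already sufficient.
- The product is the 8R alcohol F2, and methacrylic anhydride/DMAP then leads to 23.

Step 1 (asymmetric Baeyer–Villiger). The enantioselectivity is established for 4-alkyl and 4-aryl cyclohexanones but not for the 4-ester. The fallback desymmetrises the ketone by enantioselective deprotonation instead of oxygen insertion. It sets out from 1 and comes back at 2.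
- The appropriate enantiomer of lithium bis(1-phenylethyl)amide with Me3SiCl as internal quench (THF, −100 °C) gives the silyl enol ether F4.
- Ozonolysis of F4 with NaBH4 work-up cleaves the C1=C6 bond to give the hydroxy acid F5.
- Yamaguchi lactonisation of F5 (2,4,6-trichlorobenzoyl chloride, Et3N, then DMAP, dilute toluene) closes lactone 2.

**Further compounds**
F1 | step 12 | (5R)-3-[(tributylstannyl)methyl] analogue of aldehyde 19 (4S,6R,1(10)E) | O=CC/C(CO[Si](c1ccccc1)(c1ccccc1)C(C)(C)C)=C\CC[C@H](CO[Si](c1ccccc1)(c1ccccc1)C(C)(C)C)C[C@H]1OC(=O)C(C[Sn](CCCC)(CCCC)CCCC)=C1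
F2 | step 12 | (1(10)E,4S,6R,7R,8R)-14,15-bis(tert-butyldiphenylsilyloxy)-8-hydroxygermacra-1(10),11(13)-dien-6,12-olide (8β-OH) | O[C@@H]1C/C(CO[Si](c3ccccc3)(c3ccccc3)C(C)(C)C)=C\CC[C@H](CO[Si](c3ccccc3)(c3ccccc3)C(C)(C)C)C[C@H]2OC(=O)C(=C)[C@H]12
F3 | step 13 | (1(10)E,4S,6R,7S)-14,15-bis(tert-butyldiphenylsilyloxy)-8-oxogermacra-1(10),11(13)-dien-6,12-olide | O=C1C/C(CO[Si](c3ccccc3)(c3ccccc3)C(C)(C)C)=C\CC[C@H](CO[Si](c3ccccc3)(c3ccccc3)C(C)(C)C)C[C@H]2OC(=O)C(=C)[C@H]12
F4 | step 1 | tert-butyl (1S)-4-(trimethylsilyloxy)cyclohex-3-ene-1-carboxylate | C[Si](C)(C)OC1=CC[C@@H](C(=O)OC(C)(C)C)CC1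
F5 | step 1 | (4S)-4-(tert-butoxycarbonyl)-6-hydroxyhexanoic acid | OC(=O)CC[C@H](C(=O)OC(C)(C)C)CCO
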